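**Plan**
- Feature: ring B carries a 2,2-dimethyl-2H-pyran fused across C4'–C5' with its oxygen on C4'. It is the dehydrogenated, ring-closed form of a C5' prenyl group whose CH2 is benzylic, allylic and ortho to the C4' hydroxyl, so the pyran O–C(CH3)2 bond is cut first.
- Further cuts: the four MOM ethers, then the C2–C1' bond (aryl onto a ring A chromone), then O1–C2/C2–C3 of the chromone (one-carbon unit on an ortho-hydroxyacetophenone), then the side-chain C–OH (hydration) and the C8–CH2 bond (C-prenylation). Ring B is cut at C1'–B and C5'–CH2 back to 4,6-dibromoresorcinol.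
- Forward order: the C8 chain is installed and hydrated on ring A, the pyranone ring is closed, the ring B aryl is joined at C2, the phenols are freed, and the pyran on ring B is closed last.
- Stereochemistry: C2 (S) is the only stereocentre. It is set by a chiral diene–rhodium conjugate addition (catalyst control) and afterwards meets only neutral or acidic conditions.

Key step: step 10

Assumption: the chiral diene is taken to show the same facial preference on the chromone as on 2-cyclohexenone, which points to the (S,S)-ligand for the (2S)-flavanone; if a test addition shows the opposite sense, the (R,R)-ligand is used instead.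

**Route**

Step 1
Reactants: 1 2,4,6-trihydroxyacetophenone; 2 prenyl bromide
Product: 3 1-[2,4,6-trihydroxy-3-(3-methylbut-2-en-1-yl)phenyl]ethan-1-one
Conditions: 2 (1.0 equiv), DBU, THF, 0 °C → rt
Reagents that add atoms: none
Why: Nuclear prenylation (C-alkylation of the ambident phloroglucinol phenoxide by an allylic bromide) should give a single mono-C-prenyl isomer because the two open ring positions of 1 are equivalent, and one equivalent of bromide limits bis-alkylation.

Step 2
Reactants: 3 1-[2,4,6-trihydroxy-3-(3-methylbut-2-en-1-yl)phenyl]ethan-1-one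
Product: 4 1-[2-hydroxy-4,6-bis(methoxymethoxy)-3-(3-methylbut-2-en-1-yl)phenyl]ethan-1-one
Conditions: MOMCl (2.2 equiv), i-Pr2NEt, CH2Cl2, 0 °C
Reagents that add atoms: chloromethyl methyl ether, COCCl
Why: MOM ether formation (O-alkylation with an α-chloro ether) should take the non-chelated para hydroxyl first and then the less hindered ortho hydroxyl, leaving free the hydrogen-bonded hydroxyl flanked by acetyl and prenyl, which later becomes O1 and so places the chain at C8.

Step 3
Reactants: 4 1-[2-hydroxy-4,6-bis(methoxymethoxy)-3-(3-methylbut-2-en-1-yl)phenyl]ethan-1-one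
Product: 5 1-[2-hydroxy-3-(3-hydroxy-3-methylbutyl)-4,6-bis(methoxymethoxy)phenyl]ethan-1-one
Conditions: Co(acac)2 (20 mol %), PhSiH3, O2 (1 atm), THF, rt
Reagents that add atoms: dioxygen, O=O
Why: Mukaiyama hydration (hydrogen-atom transfer from a cobalt hydride to the trisubstituted alkene, trapping of the tertiary radical by O2 and reduction of the peroxide) should give the Markovnikov tertiary alcohol under neutral radical conditions that avoid acid-induced chroman formation with the neighbouring phenol.

Step 4
Reactants: 5 1-[2-hydroxy-3-(3-hydroxy-3-methylbutyl)-4,6-bis(methoxymethoxy)phenyl]ethan-1-one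
Product: 7 8-(3-hydroxy-3-methylbutyl)-5,7-bis(methoxymethoxy)-4H-chromen-4-one, via enaminone 6 (not isolated)
Conditions: DMF–DMA, toluene, 90 °C; then AcOH, 60 °C
Reagents that add atoms: N,N-dimethylformamide dimethyl acetal, CN(C)C(OC)OC
Why: The enaminone route to chromones (condensation at the acetyl methyl, then acid-promoted addition of the only free phenol to the β-carbon and loss of dimethylamine) should close the pyranone, with acetic acid mild enough to spare the MOM ethers and the tertiary alcohol.

Step 5
Reactants: 8 4,6-dibromoresorcinol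
Product: 9 1,5-dibromo-2,4-bis(methoxymethoxy)benzene
Conditions: MOMCl (2.5 equiv), i-Pr2NEt, CH2Cl2, 0 °C → rt
Reagents that add atoms: chloromethyl methyl ether, COCCl
Why: Standard MOM protection of both phenols gives ethers that survive organolithium chemistry and stabilise an ortho aryllithium by chelation.

Step 6
Reactants: 9 1,5-dibromo-2,4-bis(methoxymethoxy)benzene; 2 prenyl bromide
Product: 12 1-bromo-2,4-bis(methoxymethoxy)-5-(3-methylbut-2-en-1-yl)benzene, via aryllithium 10 (not isolated), via arylcopper 11 (not isolated)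
Conditions: n-BuLi (1.0 equiv), THF, −78 °C; CuBr·SMe2 (1.0 equiv); 2, −78 → 0 °C
Reagents that add atoms: none
Why: Bromine–lithium exchange at one of the two equivalent bromides, transmetalation to copper and copper-mediated aryl–allyl coupling at the primary carbon of prenyl bromide should give the linear prenyl arene, with the second bromide untouched at −78 °C by one equivalent of n-BuLi.

Step 7
Reactants: 12 1-bromo-2,4-bis(methoxymethoxy)-5-(3-methylbut-2-en-1-yl)benzene
Product: 14 [2,4-bis(methoxymethoxy)-5-(3-methylbut-2-en-1-yl)phenyl]boronic acid, via aryllithium 13 (not isolated)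
Conditions: n-BuLi (1.1 equiv), THF, −78 °C; B(Oi-Pr)3, −78 °C → rt; aq. NH4Cl
Reagents that add atoms: triisopropyl borate, CC(C)OB(OC(C)C)OC(C)C; water, O
Why: A second bromine–lithium exchange followed by electrophilic borylation and mild hydrolysis is the standard route to arylboronic acids, and at −78 °C exchange should outrun deprotonation of the allylic and benzylic positions.

Step 8
Reactants: 7 8-(3-hydroxy-3-methylbutyl)-5,7-bis(methoxymethoxy)-4H-chromen-4-one; 14 [2,4-bis(methoxymethoxy)-5-(3-methylbut-2-en-1-yl)phenyl]boronic acid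
Product: 15 (2S)-2-[2,4-bis(methoxymethoxy)-5-(3-methylbut-2-en-1-yl)phenyl]-8-(3-hydroxy-3-methylbutyl)-5,7-bis(methoxymethoxy)-2,3-dihydro-4H-chromen-4-one
Conditions: [Rh(C2H4)2Cl]2 (3 mol %), (1S,4S)-2,5-diphenylbicyclo[2.2.2]octa-2,5-diene (6.6 mol %), 14 (2.5 equiv), KOH (10 mol %), 1,4-dioxane–H2O (10:1), 40 °C
Reagents that add atoms: none
Why: In this Hayashi–Miyaura asymmetric 1,4-addition the aryl group passes from boron to a monovalent rhodium hydroxide, the chiral diene directs carborhodation to one face of the chromone C2=C3 bond and so sets C2 as S, and protonolysis of the rhodium enolate releases the flavanone, while only catalytic base limits retro-oxa-Michael opening.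

Step 9
Reactants: 15 (2S)-2-[2,4-bis(methoxymethoxy)-5-(3-methylbut-2-en-1-yl)phenyl]-8-(3-hydroxy-3-methylbutyl)-5,7-bis(methoxymethoxy)-2,3-dihydro-4H-chromen-4-one
Product: 16 (2S)-2-[2,4-dihydroxy-5-(3-methylbut-2-en-1-yl)phenyl]-5,7-dihydroxy-8-(3-hydroxy-3-methylbutyl)-2,3-dihydro-4H-chromen-4-one
Conditions: aq. HCl (3 M), MeOH–THF, rt → 40 °C
Reagents that add atoms: none
Why: Acid-catalysed transacetalisation of the four aryl MOM ethers to methanol should be much faster at this acidity than ionisation of the tertiary alcohol or protonation of the prenyl alkene, and without base the flavanone should not open, so C2 should keep its configuration.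

Step 10
Reactants: 16 (2S)-2-[2,4-dihydroxy-5-(3-methylbut-2-en-1-yl)phenyl]-5,7-dihydroxy-8-(3-hydroxy-3-methylbutyl)-2,3-dihydro-4H-chromen-4-one
Product: 18 (2S)-5,7-dihydroxy-8-(3-hydroxy-3-methylbutyl)-2-(7-hydroxy-2,2-dimethyl-2H-chromen-6-yl)-2,3-dihydro-4H-chromen-4-one, via ortho-quinone methide 17 (not isolated)
Conditions: DDQ (1.05 equiv), 1,4-dioxane, rt
Reagents that add atoms: none
Why: DDQ takes a hydride from the C5' CH2, the only C–H that is at once benzylic, allylic and ortho/para to two phenolic hydroxyls, and loss of the C4' hydroxyl proton gives the ortho-quinone methide 17, a 1-oxatriene (O=C4'–C5'=CH–CH=C(CH3)2). Thermal oxa-6π electrocyclisation of 17 forms the O–C(CH3)2 bond, closes the six-membered pyran and restores the aromaticity of ring B; the closest known reaction is the DDQ cyclodehydrogenation of ortho-prenylphenols to 2,2-dimethyl-2H-chromenes. The ring closes in the 6π-electrocyclic mode (formally 6-endo at the dimethyl-substituted carbon), no stereocentre is created and C2 is not involved, so the (2S) configuration is carried through. Regioselectivity is fixed by the substrate because the C4' hydroxyl is the only one ortho to the prenyl group, while the para C2' hydroxyl can at most give a para-quinone methide that cannot cyclise and should return through the common cation by proton exchange. Chemoselectivity over hydride loss from C2–H (which would lead to the flavone) and from the saturated C8 chain rests on the far better stabilised allyl–benzyl cation, on ring A being deactivated by the hydrogen-bonded C4 carbonyl, and on one equivalent of oxidant at room temperature.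

**Compound list**

1 | 2,4,6-trihydroxyacetophenone | CC(=O)c1c(O)cc(O)cc1O | starting material
2 | prenyl bromide (1-bromo-3-methylbut-2-ene) | CC(C)=CCBr | starting material
3 | 1-[2,4,6-trihydroxy-3-(3-methylbut-2-en-1-yl)phenyl]ethan-1-one | CC(=O)c1c(O)c(CC=C(C)C)c(O)cc1O | intermediate
4 | 1-[2-hydroxy-4,6-bis(methoxymethoxy)-3-(3-methylbut-2-en-1-yl)phenyl]ethan-1-one | CC(=O)c1c(O)c(CC=C(C)C)c(OCOC)cc1OCOC | intermediate
5 | 1-[2-hydroxy-3-(3-hydroxy-3-methylbutyl)-4,6-bis(methoxymethoxy)phenyl]ethan-1-one | CC(=O)c1c(O)c(CCC(C)(C)O)c(OCOC)cc1OCOC | intermediate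
6 | (E)-3-(dimethylamino)-1-[2-hydroxy-3-(3-hydroxy-3-methylbutyl)-4,6-bis(methoxymethoxy)phenyl]prop-2-en-1-one (enaminone) | CN(C)/C=C/C(=O)c1c(O)c(CCC(C)(C)O)c(OCOC)cc1OCOC | intermediate
7 | 8-(3-hydroxy-3-methylbutyl)-5,7-bis(methoxymethoxy)-4H-chromen-4-one | O=c1ccoc2c(CCC(C)(C)O)c(OCOC)cc(OCOC)c12 | intermediate
8 | 4,6-dibromoresorcinol | Oc1cc(O)c(Br)cc1Br | starting material
9 | 1,5-dibromo-2,4-bis(methoxymethoxy)benzene | COCOc1cc(OCOC)c(Br)cc1Br | intermediate
10 | [5-bromo-2,4-bis(methoxymethoxy)phenyl]lithium (aryllithium) | [Li]c1cc(Br)c(OCOC)cc1OCOC | intermediate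
11 | [5-bromo-2,4-bis(methoxymethoxy)phenyl]copper (arylcopper) | [Cu]c1cc(Br)c(OCOC)cc1OCOC | intermediate
12 | 1-bromo-2,4-bis(methoxymethoxy)-5-(3-methylbut-2-en-1-yl)benzene | COCOc1cc(OCOC)c(CC=C(C)C)cc1Br | intermediate
13 | [2,4-bis(methoxymethoxy)-5-(3-methylbut-2-en-1-yl)phenyl]lithium (aryllithium) | [Li]c1cc(CC=C(C)C)c(OCOC)cc1OCOC | intermediate
14 | [2,4-bis(methoxymethoxy)-5-(3-methylbut-2-en-1-yl)phenyl]boronic acid | OB(O)c1cc(CC=C(C)C)c(OCOC)cc1OCOC | intermediate
15 | (2S)-2-[2,4-bis(methoxymethoxy)-5-(3-methylbut-2-en-1-yl)phenyl]-8-(3-hydroxy-3-methylbutyl)-5,7-bis(methoxymethoxy)-2,3-dihydro-4H-chromen-4-one | CC(C)(O)CCc1c(OCOC)cc(OCOC)c2c1O[C@H](c1cc(CC=C(C)C)c(OCOC)cc1OCOC)CC2=O | intermediate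
16 | (2S)-2-[2,4-dihydroxy-5-(3-methylbut-2-en-1-yl)phenyl]-5,7-dihydroxy-8-(3-hydroxy-3-methylbutyl)-2,3-dihydro-4H-chromen-4-one | CC(C)(O)CCc1c(O)cc(O)c2c1O[C@H](c1cc(CC=C(C)C)c(O)cc1O)CC2=O | intermediate
17 | ortho-quinone methide of 16: the C4' oxygen is a carbonyl and C5' carries an exocyclic (Z)-3-methylbuta-1,3-dienylidene unit, (2S) | CC(C)=C/C=C1\C(=O)C=C(O)C([C@@H]2CC(=O)c3c(O)cc(O)c(CCC(C)(C)O)c3O2)=C1 | intermediate
18 | (2S)-5,7-dihydroxy-8-(3-hydroxy-3-methylbutyl)-2-(7-hydroxy-2,2-dimethyl-2H-chromen-6-yl)-2,3-dihydro-4H-chromen-4-one | CC(C)(O)CCc1c(O)cc(O)c2c1O[C@H](c1cc3c(cc1O)OC(C)(C)C=C3)CC2=O | target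

**Step count**
Total: 10 steps. Longest linear sequence: 7 steps (steps 1–4, then 8–10); the ring B branch is steps 5–7.

**Steps most likely to fail, with fallbacks**

Step 8. The ortho-alkoxy, electron-rich boronic acid may lose boron by protodeboronation faster than it transfers to rhodium, the 5-alkoxy chromone may insert slowly, and facial selectivity may be poor with the hindered aryl group. The fallback sets out from 12 and 5 and comes back at 15. Bromine–lithium exchange of 12 as in step 7 gives aryllithium 13, which on quenching with DMF and aqueous work-up should give 2,4-bis(methoxymethoxy)-5-(3-methylbut-2-en-1-yl)benzaldehyde F1. Claisen–Schmidt condensation of F1 with acetophenone 5 (KOH, EtOH–H2O, rt) should give the chalcone (E)-1-[2-hydroxy-3-(3-hydroxy-3-methylbutyl)-4,6-bis(methoxymethoxy)phenyl]-3-[2,4-bis(methoxymethoxy)-5-(3-methylbut-2-en-1-yl)phenyl]prop-2-en-1-one F2. Oxa-Michael ring closure (NaOAc, EtOH, reflux) should then give the racemic protected flavanone F3. Preparative HPLC on a polysaccharide chiral stationary phase separates 15 from the (2R)-enantiomer F4, which can be returned to the racemate by base-mediated ring opening and reclosure.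

Step 10. The unprotected polyphenol may be over-oxidised, the cation may be diverted through the para-quinone methide into adducts with the reduced quinone, or the flavanone may be dehydrogenated. The fallback sets out from 16 and comes back at 18 without a hydride-abstracting oxidant. Selenoetherification with N-(phenylseleno)phthalimide (CH2Cl2, −20 °C) should open the seleniranium ion at the tertiary carbon with the C4' hydroxyl (6-endo) and give the 3-(phenylselanyl)-2,2-dimethylchroman-fused flavanone F6 as a mixture at the selenium-bearing carbon. Oxidation with H2O2 (THF, 0 °C) gives the selenoxide F7, whose syn-elimination can only take the benzylic hydrogen and so should deliver the chromene 18.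

Step 9. Under protic acid the freed C4' hydroxyl may add to the prenyl alkene, the tertiary alcohol may ionise and close onto the C7 hydroxyl (chroman formation in either case), or C2 may epimerise through ring opening. The fallback sets out from 15 and comes back at 16 by exchanging acetal for silyl protection under non-protic conditions. TMSOTf with 2,2'-bipyridyl (MeCN, 0 °C → rt) should transfer the methoxymethyl groups to the bipyridyl and give the pentakis(trimethylsilyl) ether F5 (four aryl silyl ethers and the silylated tertiary alcohol). F5 is then hydrolysed to 16 with water and a trace of citric acid in MeOH at 0 °C.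

**Further compounds**
F1 | step 8 | 2,4-bis(methoxymethoxy)-5-(3-methylbut-2-en-1-yl)benzaldehyde | O=Cc1cc(CC=C(C)C)c(OCOC)cc1OCOC
F2 | step 8 | (E)-1-[2-hydroxy-3-(3-hydroxy-3-methylbutyl)-4,6-bis(methoxymethoxy)phenyl]-3-[2,4-bis(methoxymethoxy)-5-(3-methylbut-2-en-1-yl)phenyl]prop-2-en-1-one | CC(C)(O)CCc1c(O)c(C(=O)/C=C/c2cc(CC=C(C)C)c(OCOC)cc2OCOC)c(OCOC)cc1OCOC
F3 | step 8 | racemic 2-[2,4-bis(methoxymethoxy)-5-(3-methylbut-2-en-1-yl)phenyl]-8-(3-hydroxy-3-methylbutyl)-5,7-bis(methoxymethoxy)-2,3-dihydro-4H-chromen-4-one | CC(C)(O)CCc1c(OCOC)cc(OCOC)c2c1OC(c1cc(CC=C(C)C)c(OCOC)cc1OCOC)CC2=O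
F4 | step 8 | (2R)-enantiomer of 15 | CC(C)(O)CCc1c(OCOC)cc(OCOC)c2c1O[C@@H](c1cc(CC=C(C)C)c(OCOC)cc1OCOC)CC2=O
F5 | step 9 | (2S)-2-[5-(3-methylbut-2-en-1-yl)-2,4-bis(trimethylsilyloxy)phenyl]-8-[3-methyl-3-(trimethylsilyloxy)butyl]-5,7-bis(trimethylsilyloxy)-2,3-dihydro-4H-chromen-4-one | C[Si](C)(C)OC(C)(C)CCc1c(O[Si](C)(C)C)cc(O[Si](C)(C)C)c2c1O[C@H](c1cc(CC=C(C)C)c(O[Si](C)(C)C)cc1O[Si](C)(C)C)CC2=O
F6 | step 10 | (2S)-5,7-dihydroxy-8-(3-hydroxy-3-methylbutyl)-2-[7-hydroxy-2,2-dimethyl-3-(phenylselanyl)-3,4-dihydro-2H-chromen-6-yl]-2,3-dihydro-4H-chromen-4-one | CC(C)(O)CCc1c(O)cc(O)c2c1O[C@H](c1cc3c(cc1O)OC(C)(C)C([Se]c1ccccc1)C3)CC2=O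
F7 | step 10 | selenoxide of F6 | CC(C)(O)CCc1c(O)cc(O)c2c1O[C@H](c1cc3c(cc1O)OC(C)(C)C([Se](=O)c1ccccc1)C3)CC2=O
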